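The rate constants were chosen freely, and the outcome is calculated.

Count G.J.Q together with its D, in percent of the J charged, and follow one J on its way there.

    J + Q → J.Q (k1 = 4.1 × 10⁻⁵ M⁻¹ s⁻¹)
    G + J.Q → G.J.Q (k2 = 1.2 × 10⁻⁴ M⁻¹ s⁻¹)
    G.J.Q ⇌ L (K3 = 2.3, k3 = 1.0 × 10⁻⁴ s⁻¹)
    Q + G.J.Q ⇌ D, settled at all times (K4 = 1.5 M⁻¹)
    J.Q → Z (k5 = 4.0 × 10⁻⁶ s⁻¹)

common to all: J 0.10 M; time 30 h
- autumn: Q 0.300 M; G 0.110 M (fed, over 40 min); all else is in the flask from the start; the feed brings no volume worth counting
- noon: Q 0.300 M (fed, over 6.0 h); G 0.110 M; all else is in the flask from the start; the feed brings no volume worth counting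
- winter: Q 0.300 M; G 0.110 M; everything together at the start
- summer: Q 0.300 M; G 0.110 M (in portions, 4, over 6.0 h); first portion at the start, last at 6.0 h
- dawn: Q 0.300 M; G 0.110 M (fed, over 6.0 h); all else is in the flask from the start; the feed brings no volume worth counting

- the flask that comes out highest in amount of G.J.Q, in percent of the J charged, or "all alike" when all lie within 1.5 percentage points (autumn / noon / winter / summer / dawn / all alike)
- G.J.Q at the end, in percent of the J charged, autumn
- G.J.Q at the end, in percent of the J charged, noon
- G.J.Q at the end, in percent of the J charged, winter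
- G.J.Q at the end, in percent of the J charged, summer
- G.J.Q at the end, in percent of the J charged, dawn

- G.J.Q is meant together with its D
- run time (autumn): 30 h

Take one J once Q has bound it as J.Q. At the first fork G captures it or it leaves as Z, and with G as charged the capture chance is 76.7%. At the second fork the balances with L and D leave 38.7% of the captured pool as G.J.Q, with Q as charged. Multiply them to 29.7%, the end chance: the chance that a J leaving J.Q stands as G.J.Q once the exchange with L has balanced.

Now reckon winter with Q and G held at their charges, the pseudo-first-order picture. J falls at 0.0443 h⁻¹ and J.Q at 0.0619 h⁻¹, so at 30 h J.Q holds 27.3% and 46.2% has left it. Solve two extremes. With the exchange frozen, G.J.Q is the whole pool, 35.4%. With the exchange instant, it is 13.7%. Place winter near the second, because in winter the half-life of free G.J.Q by step 3 alone, forward rate only, is 1.9 h, short against 30 h. Q and G fall as they are used, and I expect a little less.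

Dosing G over 6.0 h in dawn should cost little, because the half-life of J by step 1 alone with Q as charged, 16 h, is longer than that dosing. Count the feed of Q over 6.0 h in noon as a mean delay of 3.00 h, and the estimate is 12.2%. That gap of 1.5 percentage points against a margin of 1.5 points is too close to call by hand, so lean narrowly towards calling the flasks alike.

The forecast gives 12.3% for autumn, 11.5% for noon, 12.3% for winter, 12.2% for summer and 12.2% for dawn, hence all alike: “Dosing G barely matters, since J.Q is scarce early.” My held-charge figure of 13.7% stands higher than its winter value.

The flasks give 12.4% for autumn, 11.4% for noon, 12.4% for winter, 12.3% for summer and 12.3% for dawn: all alike. The neighbour of autumn charged with 0.028 M of G has, with its G and Q as charged, an end chance of 17.7%, and at 30.0 h G.J.Q makes up 17.4% of what has left its J.Q. Autumn has not come to rest: at 30.0 h it holds 32.1% of the J charged as J and 28.0% as J.Q. At 300 h autumn's J is down to 0.0117%, its G.J.Q reaches 24.4%, and G.J.Q makes up 24.4% of what has left J.Q, against the end chance of 29.7% reckoned with G and Q as charged.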